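**Plan**

Ring locants: C1 carries CO2H, C2 is =CH, C3/C4/C5 carry the 6-methylheptanoate, tiglate and acetate, C6 is the CH2.
Retrosynthesis: CO2H ⇐ allyl ester; C3 ester ⇐ formate; C1=C2 ⇐ E1cB loss of a C2 acetate; ring bond C5–C6 ⇐ attack of an open-chain C5 α-acetoxy radical on the CH2 of a 2-substituted acrylate; that radical ⇐ β-scission of the C1–C2 bond of a glucofuranose; acrylate ⇐ sugar C5 aldehyde + allyl propiolate.
Enabling feature: C6 is a methylene between the acetoxy carbinol C5 and the ester-bearing alkene carbon C1, so O–C5–C6–C1(CO2R)=C2 is the imprint of a radical addition to an acrylate CH2 with loss of an allylic group from C2. Ring carbons C2–C5 with their oxygens coincide with C5–C2 of D-glucofuranose, whose expendable C1 ends as a formate on the ring oxygen and so marks the C3 oxygen.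
Forward: tigloylate diacetone-D-glucose at O3, excise C6, add the acrylate at sugar C5, arm the anomeric oxygen, then open the furanose ring and close the cyclohexane ring in one radical cascade, swap formate for 6-methylheptanoate, free the acid.
Stereochemistry: C3 and C4 are C4 and C3 of D-glucose, carried through untouched; C5 is set in the ring closure by an all-equatorial chair transition state; the tiglate geometry comes from tigloyl chloride.

Key step: step 9

Remark: the target SMILES is read as the (3R,4R,5S) isomer, with the three ester groups 3,4-trans and 4,5-trans.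

**Step 1**
Reactants: 1 1,2:5,6-di-O-isopropylidene-α-D-glucofuranose; 2 tigloyl chloride
Product: 3 1,2:5,6-di-O-isopropylidene-3-O-tigloyl-α-D-glucofuranose
Conditions: pyridine, DMAP (cat.), CH2Cl2, 0 °C to rt
Reagents that add atoms: tigloyl chloride, C/C=C(\C)C(Cl)=O
Why: Pyridine/DMAP-mediated O-acylation of the only free hydroxyl of 1 (O3, the future C4 oxygen); no stereocenter is touched and the E geometry of the tiglate is that of the reagent.

**Step 2**
Reactants: 3 1,2:5,6-di-O-isopropylidene-3-O-tigloyl-α-D-glucofuranose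
Product: 5 1,2-O-isopropylidene-3-O-tigloyl-α-D-xylo-pentodialdo-1,4-furanose, via glycol 4 (not isolated)
Conditions: H5IO6 (1.2 equiv), EtOAc, rt
Reagents that add atoms: none
Why: Periodic acid hydrolyses the more labile terminal 5,6-acetonide and cleaves the freed glycol in the same flask (periodate glycol cleavage), excising C6 and leaving the cis-fused 1,2-acetonide, the tiglate and C4 untouched.

**Step 3**
Reactants: 6 propiolic acid; 7 allyl alcohol
Product: 8 allyl propiolate
Conditions: TsOH·H2O (cat.), benzene, reflux, Dean–Stark; distillation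
Reagents that add atoms: allyl alcohol, C=CCO
Why: Fischer esterification driven by azeotropic removal of water.

**Step 4**
Reactants: 5 1,2-O-isopropylidene-3-O-tigloyl-α-D-xylo-pentodialdo-1,4-furanose; 8 allyl propiolate
Product: 10 allyl 6-deoxy-1,2-O-isopropylidene-6-methylidene-3-O-tigloyl-α-D-gluco-heptofuranuronate together with its C5 epimer (sugar C5 carbinol bonded to the α-carbon of allyl acrylate), via vinylalane 9 (not isolated)
Conditions: 8, DIBAL-H (1.0 equiv), NMO, THF, 0 °C; then 5, 0 °C to rt; Rochelle salt work-up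
Reagents that add atoms: allyl propiolate, C#CC(=O)OCC=C
Why: Vinylalumination: DIBAL-H/NMO adds hydride to the alkyne terminus of 8 to give the α-aluminated acrylate 9, which adds to the aldehyde under amine-free conditions (a Morita–Baylis–Hillman adduct without the base that would eliminate the β-tigloyloxy group); the new C5 carbinol forms unselectively, which is harmless because this carbon becomes the sp2 C2 of the target.

**Step 5**
Reactants: 10 allylic alcohol (C5 epimers); 11 acetic anhydride
Product: 12 allyl 5-O-acetyl-6-deoxy-1,2-O-isopropylidene-6-methylidene-3-O-tigloyl-heptofuranuronate (C5 epimers)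
Conditions: Ac2O, pyridine, DMAP (cat.), CH2Cl2, 0 °C
Reagents that add atoms: acetic anhydride, CC(=O)OC(C)=O
Why: Standard acetylation; the acetate blocks O5 so that only the furanose form is possible after step 6, and it is the leaving group that later places the C1=C2 double bond.

**Step 6**
Reactants: 12 allylic acetate (C5 epimers)
Product: 13 allyl 5-O-acetyl-6-deoxy-6-methylidene-3-O-tigloyl-heptofuranuronate (free 1,2-diol, anomers, C5 epimers)
Conditions: TFA/H2O (9:1), 0 °C; co-evaporation with toluene
Reagents that add atoms: water, O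
Why: Acid hydrolysis of the anomeric acetonide at low temperature, which the esters, the allyl ester and the electron-poor allylic acetate should tolerate.

**Step 7**
Reactants: 13 lactol diol; 14 trimethyl orthoacetate
Product: 16 allyl 2,5-di-O-acetyl-6-deoxy-6-methylidene-3-O-tigloyl-heptofuranuronate (free anomeric OH), via orthoester 15 (not isolated)
Conditions: MeC(OMe)3, CSA (cat.), CH2Cl2, rt; then 80% aq. AcOH, rt
Reagents that add atoms: trimethyl orthoacetate, CC(OC)(OC)OC; water, O
Why: The 1,2-cis diol of the α-anomer (reached by mutarotation) closes to the bicyclic orthoacetate 15, whose mild acid hydrolysis opens by the known orthoester route to the 2-O-acetyl hemiacetal, so O2 (the future C5 acetate oxygen) is acetylated without any nucleophile that could attack the allylic acetate.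

**Step 8**
Reactants: 16 2-O-acetyl lactol; 17 N-hydroxyphthalimide
Product: 18 N-glycosyloxyphthalimide of 16 (anomeric O–N(phthaloyl); anomers, C5 epimers)
Conditions: PPh3, DIAD, THF, 0 °C to rt
Reagents that add atoms: N-hydroxyphthalimide, O=C1c2ccccc2C(=O)N1O
Why: Mitsunobu reaction of the hemiacetal hydroxyl with the acidic N–OH of 17 gives a stable reductive precursor of the anomeric alkoxy radical; the anomeric configuration is irrelevant.

**Step 9**
Reactants: 18 N-glycosyloxyphthalimide
Product: 20 allyl (3R,4R,5S)-5-acetoxy-3-(formyloxy)-4-(tigloyloxy)cyclohex-1-ene-1-carboxylate, via cyclohexane ester 19 (not isolated)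
Conditions: Ir(ppy)3 (1 mol %), Hantzsch ester (1.5 equiv), degassed MeCN (0.02 M), blue LEDs, rt; then DBU (3 equiv), 0 °C to rt
Reagents that add atoms: none
Why: Proposed new method: single-electron reduction of the N-alkoxyphthalimide by photoexcited Ir(ppy)3 breaks the N–O bond to the anomeric alkoxy radical, whose β-scission of the sugar C1–C2 bond leaves C1 as the formate on the former ring oxygen and gives a secondary α-acetoxy radical at sugar C2; this nucleophilic radical adds to the CH2 terminus of the tethered 2-substituted acrylate, the α-ester radical is quenched by the Hantzsch ester to 19, and DBU then expels the β-acetoxy group (E1cB) to place the C1=C2 double bond. The closest known reactions are the reductive fragmentation of anomeric alkoxy radicals from N-glycosyloxyphthalimides with capture of the C2 radical, and Giese-type 6-endo cyclisations of 5-(alkoxycarbonyl)hex-5-enyl radicals; joining them in one ring-forming cascade is the new element. The cyclohexane ring closes in the 6-endo-trig mode. The new C5 stereocenter is set by the sugar-derived C3/C4 centres in a chair-like transition state in which the formyloxy and tigloyloxy groups are equatorial and the acetoxy group on the radical carbon also sits equatorial, giving the 4,5-trans (all-trans) triad; the C1 and C2 centres of 19 are erased by the elimination. The step needs β-scission to outrun hydrogen transfer to the alkoxy radical (secured by the anomeric oxygen and the acetoxy group, which stabilise both fragments), 6-endo to beat 5-exo (secured by the ester on the internal alkene carbon, which makes the CH2 terminus the polarity-matched, unhindered site) and cyclisation to beat reduction of the open radical (secured by the slow hydrogen donor and dilution).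

**Step 10**
Reactants: 20 formate
Product: 21 allyl (3R,4S,5S)-5-acetoxy-3-hydroxy-4-(tigloyloxy)cyclohex-1-ene-1-carboxylate
Conditions: KHCO3 (0.5 equiv), MeOH, 0 °C, short reaction time
Reagents that add atoms: none
Why: Formates undergo base-catalysed methanolysis far faster than acetates, tiglates or conjugated esters, so brief bicarbonate/methanol at 0 °C should unmask only the allylic C3 hydroxyl.

**Step 11**
Reactants: 21 allylic alcohol; 22 6-methylheptanoic acid
Product: 23 allyl (3R,4R,5S)-5-acetoxy-3-[(6-methylheptanoyl)oxy]-4-(tigloyloxy)cyclohex-1-ene-1-carboxylate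
Conditions: EDC·HCl, DMAP (cat.), CH2Cl2, 0 °C to rt
Reagents that add atoms: 6-methylheptanoic acid, CC(C)CCCCC(=O)O
Why: Steglich esterification of the single free hydroxyl; no stereocenter is involved.

**Step 12**
Reactants: 23 allyl ester
Product: 24 (3R,4R,5S)-5-acetoxy-3-[(6-methylheptanoyl)oxy]-4-{[(E)-2-methylbut-2-enoyl]oxy}cyclohex-1-ene-1-carboxylic acid (target)
Conditions: Pd(PPh3)4 (5 mol %), N-methylaniline (2 equiv), THF, 0 °C to rt
Reagents that add atoms: none
Why: Tsuji–Trost deallylation: zerovalent palladium ionises the unhindered primary allyl ester and N-methylaniline takes up the allyl group under non-basic conditions, while the ring C3 ester, whose anti face is shielded by the neighbouring tiglate, should ionise far more slowly.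

**Compound list**

1 | 1,2:5,6-di-O-isopropylidene-α-D-glucofuranose | CC1(C)OC[C@@H](O1)[C@@H]2[C@H](O)[C@H]3OC(C)(C)O[C@H]3O2 | starting material
2 | tigloyl chloride, (E)-2-methylbut-2-enoyl chloride | C/C=C(\C)C(Cl)=O | starting material
3 | 1,2:5,6-di-O-isopropylidene-3-O-tigloyl-α-D-glucofuranose | CC1(C)OC[C@@H](O1)[C@@H]2[C@H](OC(=O)/C(C)=C/C)[C@H]3OC(C)(C)O[C@H]3O2 | intermediate
4 | 1,2-O-isopropylidene-3-O-tigloyl-α-D-glucofuranose (5,6-glycol, not isolated) | OC[C@@H](O)[C@@H]1[C@H](OC(=O)/C(C)=C/C)[C@H]2OC(C)(C)O[C@H]2O1 | intermediate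
5 | 1,2-O-isopropylidene-3-O-tigloyl-α-D-xylo-pentodialdo-1,4-furanose | O=C[C@@H]1[C@H](OC(=O)/C(C)=C/C)[C@H]2OC(C)(C)O[C@H]2O1 | intermediate
6 | propiolic acid | C#CC(=O)O | starting material
7 | allyl alcohol | C=CCO | starting material
8 | allyl propiolate | C#CC(=O)OCC=C | intermediate
9 | allyl 2-(diisobutylalumanyl)prop-2-enoate (vinylalane, not isolated) | C=C(C(=O)OCC=C)[Al](CC(C)C)CC(C)C | intermediate
10 | allyl 6-deoxy-1,2-O-isopropylidene-6-methylidene-3-O-tigloyl-α-D-gluco-heptofuranuronate and its C5 epimer | C=C(C(=O)OCC=C)C(O)[C@@H]1[C@H](OC(=O)/C(C)=C/C)[C@H]2OC(C)(C)O[C@H]2O1 | intermediate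
11 | acetic anhydride | CC(=O)OC(C)=O | starting material
12 | 5-O-acetate of 10 (C5 epimers) | C=C(C(=O)OCC=C)C(OC(C)=O)[C@@H]1[C@H](OC(=O)/C(C)=C/C)[C@H]2OC(C)(C)O[C@H]2O1 | intermediate
13 | allyl 5-O-acetyl-6-deoxy-6-methylidene-3-O-tigloyl-heptofuranuronate (1,2-diol; anomers, C5 epimers) | C=C(C(=O)OCC=C)C(OC(C)=O)[C@@H]1[C@H](OC(=O)/C(C)=C/C)[C@@H](O)C(O)O1 | intermediate
14 | trimethyl orthoacetate | CC(OC)(OC)OC | starting material
15 | 1,2-O-(1-methoxyethylidene) orthoester of 13 (α, cis-fused; not isolated) | C=C(C(=O)OCC=C)C(OC(C)=O)[C@@H]1[C@H](OC(=O)/C(C)=C/C)[C@H]2OC(C)(OC)O[C@H]2O1 | intermediate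
16 | allyl 2,5-di-O-acetyl-6-deoxy-6-methylidene-3-O-tigloyl-heptofuranuronate (free anomeric OH) | C=C(C(=O)OCC=C)C(OC(C)=O)[C@@H]1[C@H](OC(=O)/C(C)=C/C)[C@@H](OC(C)=O)C(O)O1 | intermediate
17 | N-hydroxyphthalimide | O=C1c2ccccc2C(=O)N1O | starting material
18 | N-glycosyloxyphthalimide of 16 (anomeric O–N(phthaloyl)) | C=C(C(=O)OCC=C)C(OC(C)=O)[C@@H]1[C@H](OC(=O)/C(C)=C/C)[C@@H](OC(C)=O)C(ON2C(=O)c3ccccc3C2=O)O1 | intermediate
19 | allyl 2,5-diacetoxy-3-(formyloxy)-4-(tigloyloxy)cyclohexane-1-carboxylate (3,4-trans, 4,5-trans; C1/C2 epimers; not isolated) | C/C=C(\C)C(=O)O[C@@H]1[C@@H](OC(C)=O)CC(C(=O)OCC=C)C(OC(C)=O)[C@H]1OC=O | intermediate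
20 | allyl (3R,4R,5S)-5-acetoxy-3-(formyloxy)-4-(tigloyloxy)cyclohex-1-ene-1-carboxylate | C/C=C(\C)C(=O)O[C@@H]1[C@@H](OC(C)=O)CC(C(=O)OCC=C)=C[C@H]1OC=O | intermediate
21 | allyl (3R,4S,5S)-5-acetoxy-3-hydroxy-4-(tigloyloxy)cyclohex-1-ene-1-carboxylate | C/C=C(\C)C(=O)O[C@@H]1[C@@H](OC(C)=O)CC(C(=O)OCC=C)=C[C@H]1O | intermediate
22 | 6-methylheptanoic acid | CC(C)CCCCC(=O)O | starting material
23 | allyl (3R,4R,5S)-5-acetoxy-3-[(6-methylheptanoyl)oxy]-4-(tigloyloxy)cyclohex-1-ene-1-carboxylate | C/C=C(\C)C(=O)O[C@@H]1[C@@H](OC(C)=O)CC(C(=O)OCC=C)=C[C@H]1OC(=O)CCCCC(C)C | intermediate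
24 | (3R,4R,5S)-5-acetoxy-3-[(6-methylheptanoyl)oxy]-4-(tigloyloxy)cyclohex-1-ene-1-carboxylic acid | C/C=C(\C)C(=O)O[C@@H]1[C@@H](OC(C)=O)CC(C(=O)O)=C[C@H]1OC(=O)CCCCC(C)C | target

**Step count and risks**

Total step count: 12. Longest linear sequence: 11 steps (steps 1, 2, 4–12).

Steps most likely to fail:

1. Step 9 (Proposed new method). The open-chain α-acetoxy radical may be reduced before it cyclises, the ring may close with poor facial selectivity at C5, or the formate may be lost during the DBU elimination. Fallback with known chemistry, using a carbonyl-derived radical instead of the fragmentation: setting out from 13, glycol cleavage with NaIO4 (THF/H2O) would give the open-chain formate aldehyde allyl 2-[(2R,3S)-1-acetoxy-2-(formyloxy)-4-oxo-3-(tigloyloxy)butyl]prop-2-enoate F1. Bu3SnH/AIBN (benzene, 80 °C, slow addition) would convert the aldehyde into an O-stannyl ketyl that closes 6-endo on the acrylate CH2 and, after destannylation, would give the cyclohexanol allyl 2-acetoxy-3-(formyloxy)-5-hydroxy-4-(tigloyloxy)cyclohexane-1-carboxylate F2. Acetylation (Ac2O, pyridine) would bring the route back at 19, which DBU converts to 20.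

2. Step 10. Methanolysis may also attack the acetate, or the tiglate may migrate from O4 to the freed O3 under base. Fallback by enzymatic hydrolysis: setting out from 20, a lipase (Candida antarctica lipase B, pH 7 phosphate buffer/MTBE, 25 °C) would hydrolyse the unhindered formate at neutral pH and come back at 21; no new compound is formed.

3. Step 4. Aldehyde 5 may lose tiglic acid by β-elimination, or the vinylalane may add sluggishly. Fallback by aldol/selenoxide elimination: setting out from 5, the lithium enolate (LDA, THF, −78 °C) of allyl 3-(phenylselanyl)propanoate F3 (from allyl acrylate and benzeneselenol) would add to the aldehyde to give the β-hydroxy selenide allyl 6-deoxy-1,2-O-isopropylidene-6-C-[(phenylselanyl)methyl]-3-O-tigloyl-heptofuranuronate F4. Oxidation with H2O2 (pyridine, CH2Cl2, 0 °C) and selenoxide syn-elimination would come back at 10.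

**Further compounds**

F1 | step 9 | allyl 2-[(2R,3S)-1-acetoxy-2-(formyloxy)-4-oxo-3-(tigloyloxy)butyl]prop-2-enoate (C1′ epimers) | C=C(C(=O)OCC=C)C(OC(C)=O)[C@@H](OC=O)[C@H](OC(=O)/C(C)=C/C)C=O
F2 | step 9 | allyl 2-acetoxy-3-(formyloxy)-5-hydroxy-4-(tigloyloxy)cyclohexane-1-carboxylate (3,4-trans, 4,5-trans; C1/C2 epimers) | C/C=C(\C)C(=O)O[C@@H]1[C@@H](O)CC(C(=O)OCC=C)C(OC(C)=O)[C@H]1OC=O
F0 | step 10 | none | none
F3 | step 4 | allyl 3-(phenylselanyl)propanoate | C=CCOC(=O)CC[Se]c1ccccc1
F4 | step 4 | allyl 6-deoxy-1,2-O-isopropylidene-6-C-[(phenylselanyl)methyl]-3-O-tigloyl-heptofuranuronate (C5/C6 isomers) | C=CCOC(=O)C(C[Se]c1ccccc1)C(O)[C@@H]1[C@H](OC(=O)/C(C)=C/C)[C@H]2OC(C)(C)O[C@H]2O1
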